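Over 15 d the solid substrate feeds the solution, and the target passes into crystals, which count as target. The isomer of the product has no solid form.

| flask | solid substrate | remark | time |
|---|---|---|---|
| Saturday's | 28 mM | run made earlier |  |
| Tuesday's | 44 mM | run made earlier |  |
| flask | 20 mM |  | 15 d |

| run | time / d | isomer of the product / % | target / % |
|---|---|---|---|
| Saturday's | 1.25 | 0 | 11 |
| Saturday's | 2.00 | 3 | 27 |
| Saturday's | 3.00 | 0 | 43 |
| Saturday's | 5.00 | 5 | 74 |
| Saturday's | 8.00 | 0 | 94 |
| Saturday's | 12.0 | 0 | 93 |
| Saturday's | 20.0 | 3 | 93 |
| Tuesday's | 1.25 | 1 | 9 |
| Tuesday's | 2.00 | 0 | 17 |
| Tuesday's | 3.00 | 0 | 26 |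
| Tuesday's | 5.00 | 0 | 49 |
| Tuesday's | 8.00 | 1 | 75 |
| Tuesday's | 12.0 | 0 | 96 |
| Tuesday's | 20.0 | 0 | 94 |

(each reading ± 2 percentage points)

* share of isomer of the product in isomer of the product plus target at 8.0 h
* share of isomer of the product in isomer of the product plus target at 50 h
* share of isomer of the product in isomer of the product plus target at 15 d

- what is said of target includes crystals
- solid substrate, crystals is a solid; its amount is given per volume of the solution
- steps thought possible: starting material <-> target; target <-> isomer of the product; isomer of the product <-> starting material; solid substrate <-> starting material; starting material -> decomposition product; crystals <-> target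
- at the start none of the solid substrate is in solution

Two extreme flasks bracket the asked share. At the kinetic end stands a solution without crystals, for which the runs give no share, so the scale takes as its yardstick the symmetric case of isomer and target formed alike: a share of 0.5 as a fraction, which is a mark on the scale and no claim about the flask. At the other end, crystals hold the dissolved target steady, so the isomer stays at one concentration, and its percentage of the charge is not what carries over. Both runs at 12.0 d and 20.0 d average 0.210 mM: this is the isomer level over crystals, a rough reading, since each point scatters by 2 percentage points. With Saturday's plateau of 93%, this reckoning gives the floor of the share: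

share at 15 d = isomer level / (charge × plateau) = 0.210 mM / (20 mM × 93%) = 1.13%

The time 8.0 h falls before the first reading at 1.25 d, so this reckoning places that share between the two ends, without a single number.

The forecast gives 3% (0% to 15%), 3% (0% to 8%) and 1% (0% to 3.5%): “I expect a small kinetic share early, possibly poorly defined, that is diluted or drained later as the target crystallises.”

The flask gives 15.6%, 4.29% and 1.21%, so the first value lies above the forecast's high end. At 15.0 d crystals make up 89.5% of the charge. The isomer level over the flask's final target of 91.8% gives 1.14%.

    starting material ⇌ target (K = 0.370, k = 0.0890 h⁻¹)
    target ⇌ isomer of the product (K = 0.480, k = 0.0410 h⁻¹)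
    isomer of the product ⇌ starting material (k = 0.0270 h⁻¹)
    solid substrate ⇌ starting material, rate k4*(cs4 - [starting material]) while solid is left; crystals form when [starting material] > cs4 (solubility = 5.90 mM, k = 0.0790 h⁻¹)
    starting material → decomposition product (k = 2.10 × 10⁻⁴ h⁻¹)
    crystals ⇌ target, rate k6*(cs6 - [target]) while solid is left; crystals form when [target] > cs6 (solubility = 0.470 mM, k = 2.80 h⁻¹)

A neighbour flask charged with 5.0 mM of solid substrate: the isomer level is 4.20% of that charge. Computed, that flask ends with 4.51% isomer, 68.1% target and a share of 6.21%.

The data were computed for an exercise; the scatter is artificial.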